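**Retrosynthetic overview**
- The target is the C1‑hydroxylated [4+2] homodimer of 8‑epi‑xanthatin. The last disconnection is a vinylogous (γ) aerobic hydroxylation at C1; before it, a Diels–Alder dimerisation forms C3–C11′ and C5–C13′ (spiro‑cyclohexene, formed last).
- 8‑epi‑Xanthatin comes from a domino ring‑closing enyne metathesis/cross‑metathesis of a cis‑lactone enyne with methyl vinyl ketone (C1=C5 and C2=C3; seven‑membered ring formed second).
- The cis‑α‑methylene‑γ‑butyrolactone (formed first) comes from a chiral‑phosphoric‑acid‑catalysed allylboration/lactonisation (C7–C8) of a β‑alkynyl aldehyde with a γ‑allyl 2‑(methoxycarbonyl)allylboronate.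
- The aldehyde (C10 stereocentre, C1–C10 bond) comes from an amine‑catalysed conjugate alkynylation of crotonaldehyde; the boronate from carbocupration of methyl propiolate and borylmethylation.
- Ring order: γ‑lactone → cycloheptene → spiro‑cyclohexene (dimerisation).

Assumptions: xanthanolide numbering is used (C1–C15 for the diene‑derived half, primed for the dienophile‑derived half); potassium trifluoro[(trimethylsilyl)ethynyl]borate is taken as a catalogue reagent; catalyst antipodes are assigned from the accepted face models of the parent reactions.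

**Route**

Step 1
Reactants: 1 (E)-crotonaldehyde; 2 potassium trifluoro[(trimethylsilyl)ethynyl]borate
Product: 3 (S)-3-methyl-5-(trimethylsilyl)pent-4-ynal
Conditions: (2R,5R)-5-benzyl-2-tert-butyl-3-methylimidazolidin-4-one·HCl (20 mol%), HF (48% aq, 1 equiv), DME, −20 °C
Reagents that add atoms: none
Why: Proposed new method: the imidazolidinone condenses with 1 to an (E)-iminium ion whose lowered LUMO is attacked at C‑β by the ipso carbon of the alkynyl–BF3⁻ π bond (β‑borate‑stabilised vinyl cation or concerted SE2‑type transfer), fluoride takes up BF3 as KBF4 and hydrolysis of the enamine releases 3 and the amine; the benzyl arm of the (2R,5R)-catalyst leaves the Si face of C‑β open, which gives (S)-C10; the closest known reaction type is the iminium‑catalysed Friedel–Crafts‑type conjugate addition of vinyl‑ and heteroaryl‑trifluoroborates to enals.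

Step 2
Reactants: 4 methyl propiolate; 5 allylmagnesium bromide; 6 2-(iodomethyl)-4,4,5,5-tetramethyl-1,3,2-dioxaborolane
Product: 8 methyl (2E)-2-[(4,4,5,5-tetramethyl-1,3,2-dioxaborolan-2-yl)methyl]hexa-2,5-dienoate, via alkenylcopper 7 (not isolated)
Conditions: 5 (2 equiv), CuBr·SMe2 (1 equiv), THF, −78 °C; then 4, −78 °C; then HMPA, 6, −78 → 0 °C
Reagents that add atoms: none
Why: syn‑Carbocupration of the ynoate followed by electrophilic trapping of the α‑cuprio acrylate with the iodomethylboronate (retention) places the allyl group cis to CH2B, the geometry that later gives the syn adduct.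

Step 3
Reactants: 3 (S)-3-methyl-5-(trimethylsilyl)pent-4-ynal; 8 methyl (2E)-2-[(4,4,5,5-tetramethyl-1,3,2-dioxaborolan-2-yl)methyl]hexa-2,5-dienoate
Product: 10 (4R,5R)-3-methylidene-5-[(2S)-2-methyl-4-(trimethylsilyl)but-3-yn-1-yl]-4-(prop-2-en-1-yl)oxolan-2-one, via borate ester 9 (not isolated)
Conditions: (S)-TRIP phosphoric acid (10 mol%), 4 Å MS, PhMe, rt → 40 °C; then p-TsOH·H2O (10 mol%), rt
Reagents that add atoms: none
Why: Chiral‑phosphoric‑acid‑catalysed allylboration through a closed chair transition state followed by allylboration–lactonisation of the 2‑alkoxycarbonyl allylboronate: the γ‑allyl group cis to CH2B sits axial and gives the syn adduct (cis‑lactone), and (S)-TRIP, hydrogen‑bonded to the pseudo‑axial boronate oxygen and the formyl H, directs attack to the Si face of the aldehyde, which sets C8 (R) and C7 (R) under catalyst control over the remote C10 centre.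

Step 4
Reactants: 10 (4R,5R)-3-methylidene-5-[(2S)-2-methyl-4-(trimethylsilyl)but-3-yn-1-yl]-4-(prop-2-en-1-yl)oxolan-2-one
Product: 11 (4R,5R)-3-methylidene-5-[(2S)-2-methylbut-3-yn-1-yl]-4-(prop-2-en-1-yl)oxolan-2-one
Conditions: TBAF (1.1 equiv), AcOH (1.1 equiv), THF, 0 °C
Reagents that add atoms: none
Why: Fluoride‑induced protodesilylation of the alkynylsilane, buffered with AcOH so that the α‑methylene lactone and the C7 centre are not touched.

Step 5
Reactants: 11 (4R,5R)-3-methylidene-5-[(2S)-2-methylbut-3-yn-1-yl]-4-(prop-2-en-1-yl)oxolan-2-one; 12 methyl vinyl ketone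
Product: 14 8-epi-xanthatin, via vinyl triene 13 (not isolated)
Conditions: Hoveyda–Grubbs II (10 mol%), 12 (6 equiv), CH2Cl2, 40 °C
Reagents that add atoms: none
Why: Domino ring‑closing enyne metathesis/cross‑metathesis: the Ru carbene formed at the allyl terminus closes the seven‑membered ring onto the alkyne to give the 1‑vinylcycloheptene 13, whose vinyl group undergoes E‑selective cross‑metathesis with excess 12, while the electron‑poor 1,1‑disubstituted methylene lactone stays inert and no stereocentre is touched.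

Step 6
Reactants: 14 8-epi-xanthatin (two molecules, one as diene and one as dienophile)
Product: 15 endo Diels–Alder dimer of 8-epi-xanthatin (3S,5S,7R,8R,10S,11′S,7′R,8′R,10′S; C1=C2 in the new cyclohexene, 3-acetyl, 3-H cis to 5-H)
Conditions: neat (or 2 M in PhMe), BHT (5 mol%), Ar, dark, 90 °C, 36 h
Reagents that add atoms: none
Why: Thermal intermolecular Diels–Alder homodimerisation in which the s‑cis C5=C1–C2=C3 diene adds to the exocyclic C11′=C13′ of a second molecule with "ortho" regiochemistry (largest diene HOMO coefficient at C5 pairs with the CH2 terminus), endo (lactone C=O under the diene), on the convex face of the cis‑fused dienophile (anti to C6′/C9′) and on the diene face anti to the pseudo‑axial 10‑H, which sets C5 (S), C11′ (S) and the transient C3 centre.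

Step 7
Reactants: 15 endo Diels–Alder dimer of 8-epi-xanthatin
Product: 17 target CNP0168949.1, via hydroperoxide 16 (not isolated)
Conditions: O2 (1 atm), DBU (1.2 equiv), P(OEt)3 (2 equiv), MeCN, 0 °C
Reagents that add atoms: dioxygen, O=O
Why: Base‑mediated aerobic vinylogous (γ) hydroxylation of a β,γ‑unsaturated ketone: DBU removes the doubly activated 3‑H, the extended enolate is trapped by O2 at C1 by axial attack anti to 5‑H and 10‑H (trans ring fusion, C1 (S)), the C2=C3 bond moves into conjugation with the acetyl group, and P(OEt)3 reduces hydroperoxide 16 in situ.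

**Compound list**
1 | (E)-crotonaldehyde | C/C=C/C=O | starting material
2 | potassium trifluoro[(trimethylsilyl)ethynyl]borate | C[Si](C)(C)C#C[B-](F)(F)F.[K+] | starting material
3 | (S)-3-methyl-5-(trimethylsilyl)pent-4-ynal | O=CC[C@H](C)C#C[Si](C)(C)C | intermediate
4 | methyl propiolate | C#CC(=O)OC | starting material
5 | allylmagnesium bromide | C=CC[Mg]Br | starting material
6 | 2-(iodomethyl)-4,4,5,5-tetramethyl-1,3,2-dioxaborolane | ICB1OC(C)(C)C(C)(C)O1 | starting material
7 | methyl (2Z)-2-cuprio-hexa-2,5-dienoate (alkenylcopper, present as its allylcuprate; not isolated) | C=CC/C=C(\[Cu])C(=O)OC | intermediate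
8 | methyl (2E)-2-[(4,4,5,5-tetramethyl-1,3,2-dioxaborolan-2-yl)methyl]hexa-2,5-dienoate (allyl cis to CH2B) | C=CC/C=C(\CB1OC(C)(C)C(C)(C)O1)C(=O)OC | intermediate
9 | methyl (3R,4R,6S)-6-methyl-2-methylidene-3-(prop-2-en-1-yl)-4-[(4,4,5,5-tetramethyl-1,3,2-dioxaborolan-2-yl)oxy]-8-(trimethylsilyl)oct-7-ynoate (syn borate ester; not isolated) | C=C(C(=O)OC)[C@@H](CC=C)[C@H](OB1OC(C)(C)C(C)(C)O1)C[C@H](C)C#C[Si](C)(C)C | intermediate
10 | (4R,5R)-3-methylidene-5-[(2S)-2-methyl-4-(trimethylsilyl)but-3-yn-1-yl]-4-(prop-2-en-1-yl)oxolan-2-one (cis-lactone) | C=C1C(=O)O[C@H](C[C@H](C)C#C[Si](C)(C)C)[C@@H]1CC=C | intermediate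
11 | (4R,5R)-3-methylidene-5-[(2S)-2-methylbut-3-yn-1-yl]-4-(prop-2-en-1-yl)oxolan-2-one (cis-lactone) | C=C1C(=O)O[C@H](C[C@H](C)C#C)[C@@H]1CC=C | intermediate
12 | methyl vinyl ketone (but-3-en-2-one) | C=CC(C)=O | starting material
13 | (3aR,7S,8aR)-6-ethenyl-7-methyl-3-methylidene-3,3a,4,7,8,8a-hexahydro-2H-cyclohepta[b]furan-2-one (not isolated) | C=C1C(=O)O[C@@H]2C[C@H](C)C(C=C)=CC[C@H]12 | intermediate
14 | 8-epi-xanthatin, (3aR,7S,8aR)-7-methyl-3-methylidene-6-[(1E)-3-oxobut-1-en-1-yl]-3,3a,4,7,8,8a-hexahydro-2H-cyclohepta[b]furan-2-one (cis-fused lactone) | C=C1C(=O)O[C@@H]2C[C@H](C)C(/C=C/C(C)=O)=CC[C@H]12 | intermediate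
15 | endo Diels–Alder dimer of 14: bonds C3–C11′ and C5–C13′, C1=C2 alkene, 3-acetyl; (3S,5S,7R,8R,10S,11′S,7′R,8′R,10′S), 3-H cis to 5-H, lactone C12′=O cis to C6 | C=C1C(=O)O[C@@H]2C[C@H](C)C3=C[C@H](C(C)=O)[C@@]4(C[C@@H]3C[C@H]12)C(=O)O[C@@H]1C[C@H](C)C(/C=C/C(C)=O)=CC[C@@H]14 | intermediate
16 | 1-hydroperoxide of the target, (1S)-OOH trans to 5-H, C2=C3 conjugated with the acetyl group (not isolated) | C=C1C(=O)O[C@@H]2C[C@H](C)[C@@]3(OO)C=C(C(C)=O)[C@@]4(C[C@@H]3C[C@H]12)C(=O)O[C@@H]1C[C@H](C)C(/C=C/C(C)=O)=CC[C@@H]14 | intermediate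
17 | CNP0168949.1: 1-hydroxy [4+2] dimer of 8-epi-xanthatin, (1S,5S,7R,8R,10S,11′S,7′R,8′R,10′S), 1-OH trans to 5-H, both γ-lactones cis-fused, spiro centre C11′ | C=C1C(=O)O[C@@H]2C[C@H](C)[C@@]3(O)C=C(C(C)=O)[C@@]4(C[C@@H]3C[C@H]12)C(=O)O[C@@H]1C[C@H](C)C(/C=C/C(C)=O)=CC[C@@H]14 | target

**Step count**
Total steps: 7. Longest linear sequence: 6 (steps 1, 3, 4, 5, 6, 7, from crotonaldehyde).

**Steps most likely to fail and fallbacks**

Step 1 (proposed new method; the alkynyltrifluoroborate may be too weak a π‑nucleophile for the iminium ion, or the ee may be low). The fallback uses known chemistry and sets out from 1. A Rh(I)/DTBM‑SEGPHOS‑catalysed asymmetric conjugate alkynylation of the enal with (triisopropylsilyl)acetylene ([Rh(OAc)(C2H4)2]2, MeOH, 40 °C; ligand antipode chosen for the S product) gives (S)-3-methyl-5-(triisopropylsilyl)pent-4-ynal F1. This is taken through the conditions of step 3 with 8, via the TIPS borate ester F2, to the TIPS lactone F3. TBAF/AcOH (THF, rt) then removes the silyl group and the route is rejoined at 11.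

Step 6 (the homodimerisation can give regio‑ or face‑isomeric adducts or low conversion). The fallback sets out from 14 and 11. Compound 14 is used only as the diene in a crossed Diels–Alder reaction with an excess (3–5 equiv) of lactone 11, which has no diene and an unhindered methylene lactone with both ring substituents on one face (PhMe, 90 °C); this gives the cross‑adduct F4. The second seven‑membered ring is then built on the adduct by the domino enyne RCM/CM with 12 (Hoveyda–Grubbs II), via the vinyl diene F5, and the route is rejoined at 15.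

Step 7 (competing conjugation to the unreactive enone, attack of base on the methylene lactone, or the wrong C1 face).

**Further compounds**
F1 | step 1 | (S)-3-methyl-5-(triisopropylsilyl)pent-4-ynal | O=CC[C@H](C)C#C[Si](C(C)C)(C(C)C)C(C)C
F2 | step 1 | methyl (3R,4R,6S)-6-methyl-2-methylidene-3-(prop-2-en-1-yl)-4-[(4,4,5,5-tetramethyl-1,3,2-dioxaborolan-2-yl)oxy]-8-(triisopropylsilyl)oct-7-ynoate | C=C(C(=O)OC)[C@@H](CC=C)[C@H](OB1OC(C)(C)C(C)(C)O1)C[C@H](C)C#C[Si](C(C)C)(C(C)C)C(C)C
F3 | step 1 | (4R,5R)-3-methylidene-5-[(2S)-2-methyl-4-(triisopropylsilyl)but-3-yn-1-yl]-4-(prop-2-en-1-yl)oxolan-2-one | C=C1C(=O)O[C@H](C[C@H](C)C#C[Si](C(C)C)(C(C)C)C(C)C)[C@@H]1CC=C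
F4 | step 6 | crossed endo Diels–Alder adduct of 14 (diene) with 11 (dienophile): upper unit as in 15, spiro lactone carrying 7′-allyl and 8′-[(2S)-2-methylbut-3-yn-1-yl] | C=C1C(=O)O[C@@H]2C[C@H](C)C3=C[C@H](C(C)=O)[C@@]4(C[C@@H]3C[C@H]12)C(=O)O[C@H](C[C@H](C)C#C)[C@@H]4CC=C
F5 | step 6 | 1′-vinyl analogue of 15 (enyne ring-closure product of F4, before cross-metathesis) | C=C1C(=O)O[C@@H]2C[C@H](C)C3=C[C@H](C(C)=O)[C@@]4(C[C@@H]3C[C@H]12)C(=O)O[C@@H]1C[C@H](C)C(C=C)=CC[C@@H]14
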